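The route rests on disconnecting the C4–C5 bond and the C4–O bond of the cyclopent-2-enone ring (C1 ketone, C2=C3, oxygenated quaternary C4, C5 bearing the pentenyl chain, C4–O trans to that chain), an arrangement that maps onto a 2,5-disubstituted furan-2-yl carbinol. One acid-mediated operation under a chiral counter-anion should convert the furan into the carbocycle, forming both bonds and setting C4 and C5 together. Its substrate is a racemic secondary furylcarbinol with the (Z)-pent-2-enyl group on the carbinol carbon and a silyl-protected 8-hydroxyoctyl chain on the other furan α-carbon; acetylation, desilylation and a single oxidation then complete the acid.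

Key step: step 5

Remark: (Z)-hex-3-enal is sold only as a stabilised dilution and moves into conjugation on storage, so it is made fresh from (Z)-hex-3-en-1-ol and used at once.
Remark: the sense of induction of the chiral acid cannot be predicted with confidence; the enantiomer used is the one that leads to the (4S,5R) series in a first screen.

Step 1
Reactants: 1 8-bromooctan-1-ol
Product: 2 [(8-bromooctyl)oxy]triisopropylsilane
Conditions: TIPSCl, imidazole, DMAP (cat.), CH2Cl2, 0 °C → rt
Reagents that add atoms: triisopropylsilyl chloride, CC(C)[Si](Cl)(C(C)C)C(C)C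
Why: Imidazole-promoted silylation of an unhindered primary alcohol is reliable, the primary bromide is inert under these conditions, and the bulky silyl ether is chosen to survive the organolithium and acid steps that follow.

Step 2
Reactants: 3 furan; 2 [(8-bromooctyl)oxy]triisopropylsilane
Product: 5 triisopropyl{[8-(furan-2-yl)octyl]oxy}silane, via 2-lithiofuran 4 (not isolated)
Conditions: 3 (3 equiv), n-BuLi, THF, −78 → 0 °C; then 2, DMPU, 0 °C → rt
Reagents that add atoms: none
Why: Furan is deprotonated at its α-carbon and the 2-furyllithium is alkylated by the primary bromide in an SN2 reaction, the excess of furan suppressing 2,5-dialkylation.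

Step 3
Reactants: 6 (Z)-hex-3-en-1-ol
Product: 7 (Z)-hex-3-enal
Conditions: Dess–Martin periodinane, CH2Cl2, 0 °C; cold filtration, solution used at once
Reagents that add atoms: none
Why: Dess–Martin oxidation runs under near-neutral, non-enolising conditions, so the β,γ-alkene should neither migrate into conjugation nor lose its Z geometry before the aldehyde is consumed.

Step 4
Reactants: 5 triisopropyl{[8-(furan-2-yl)octyl]oxy}silane; 7 (Z)-hex-3-enal
Product: 10 (Z)-1-(5-{8-[(triisopropylsilyl)oxy]octyl}furan-2-yl)hex-3-en-1-ol (racemic), via 5-lithiofuran 8 (not isolated), via furylcerium dichloride 9 (not isolated)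
Conditions: n-BuLi, TMEDA, THF, 0 °C → rt; CeCl3 (anhydrous), THF, −78 °C; then 7, −78 °C; aq. NH4Cl
Reagents that add atoms: none
Why: Lithiation occurs at the only free furan α-position, and transmetalation to the weakly basic, oxophilic organocerium favours 1,2-addition to the easily enolised aldehyde over deprotonation; the carbinol centre forms racemic, which is of no consequence because it becomes planar in step 5.

Step 5
Reactants: 10 (Z)-1-(5-{8-[(triisopropylsilyl)oxy]octyl}furan-2-yl)hex-3-en-1-ol
Product: 11 (4S,5R)-4-hydroxy-5-[(Z)-pent-2-en-1-yl]-4-{8-[(triisopropylsilyl)oxy]octyl}cyclopent-2-en-1-one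
Conditions: enantiopure 3,3′-bis(2,4,6-triisopropylphenyl)-1,1′-binaphthyl-2,2′-diyl N-(trifluoromethylsulfonyl)phosphoramide (10 mol %, its hand chosen to give 11), H2O (5 equiv), CHCl3, 40 °C
Reagents that add atoms: water, O
Why: Proposed new method: the strong chiral Brønsted acid ionises the carbinol to a planar 5-alkylfurfuryl cation, water adds at the alkyl-bearing furan carbon, and the hemiketal opens to a 1,4-dihydroxypentadienyl cation that closes by thermal 4π conrotation to form the C4–C5 bond and, after proton loss from the oxyallyl cation, the enone. The closest known reaction types are the racemic Piancatelli rearrangement of 5-alkyl-2-furylcarbinols (ZnCl2 or Dy(OTf)3 in aqueous media), the chiral-phosphoric-acid-catalysed aza-Piancatelli rearrangement and the chiral N-triflylphosphoramide-catalysed Nazarov cyclisation, all of which pass through a pentadienyl cation of this kind. The cyclopentenone ring is closed by a 4π-electron conrotatory electrocyclisation between the former carbinol carbon and the former furan C5. Conrotation of the out,out cation fixes the relative configuration (C4–OH trans to the C5 pentenyl group, the two carbon chains cis), while the absolute configuration of C4 and C5, set together, depends on the sense of conrotation inside the hydrogen-bonded ion pair between the two O–H groups of the cation and the chiral phosphoramide anion. The step needs water capture at furan C5 and torquoselective closure to outrun loss of the allylic proton next to the cationic carbon and any unpaired background closure; the 5-alkyl group stabilises the furfuryl cation so that it forms under mild conditions, the isolated Z-alkene is too far away to trap the cation, and the primary silyl ether is inert to the acid.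

Step 6
Reactants: 11 (4S,5R)-4-hydroxy-5-[(Z)-pent-2-en-1-yl]-4-{8-[(triisopropylsilyl)oxy]octyl}cyclopent-2-en-1-one
Product: 12 (1S,5R)-4-oxo-5-[(Z)-pent-2-en-1-yl]-1-{8-[(triisopropylsilyl)oxy]octyl}cyclopent-2-en-1-yl acetate
Conditions: Ac2O, Bi(OTf)3 (2 mol %), CH2Cl2, 0 °C; pH 7 buffer
Reagents that add atoms: acetic anhydride, CC(=O)OC(C)=O
Why: Lewis-acid-catalysed acylation with Ac2O esterifies hindered tertiary alcohols at low temperature without base, so base-induced loss of the β-oxygen and epimerisation at C5 are avoided, while ionisation at C4 is disfavoured because the cation would be conjugated with the electron-poor enone.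

Step 7
Reactants: 12 (1S,5R)-4-oxo-5-[(Z)-pent-2-en-1-yl]-1-{8-[(triisopropylsilyl)oxy]octyl}cyclopent-2-en-1-yl acetate
Product: 13 (1S,5R)-1-(8-hydroxyoctyl)-4-oxo-5-[(Z)-pent-2-en-1-yl]cyclopent-2-en-1-yl acetate
Conditions: HF·pyridine, pyridine, THF, 0 °C → rt
Reagents that add atoms: none
Why: Fluoride-driven Si–O cleavage under buffered, weakly acidic conditions removes the primary silyl ether without exposing the β-acetoxy ketone to base, and the tertiary acetate, enone and Z-alkene are untouched.

Step 8
Reactants: 13 (1S,5R)-1-(8-hydroxyoctyl)-4-oxo-5-[(Z)-pent-2-en-1-yl]cyclopent-2-en-1-yl acetate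
Product: 15 8-{(1S,5R)-1-acetoxy-4-oxo-5-[(Z)-pent-2-en-1-yl]cyclopent-2-en-1-yl}octanoic acid, via aldehyde 14 (not isolated)
Conditions: TEMPO (2,2,6,6-tetramethylpiperidin-1-oxyl, 20 mol %), PhI(OAc)2 (2.5 equiv), MeCN/H2O 1:1, rt
Reagents that add atoms: water, O
Why: Oxoammonium-mediated oxidation with PhI(OAc)2 as terminal oxidant takes the primary alcohol through the aldehyde and its hydrate to the carboxylic acid in one flask under mildly acidic conditions that leave the alkene, the enone, the tertiary acetate and the C5 centre alone.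

Compound list
1 | 8-bromooctan-1-ol | OCCCCCCCCBr | starting material
2 | [(8-bromooctyl)oxy]triisopropylsilane | BrCCCCCCCCO[Si](C(C)C)(C(C)C)C(C)C | intermediate
3 | furan | c1ccoc1 | starting material
4 | 2-lithiofuran (furan-2-yllithium) | [Li]c1ccco1 | intermediate
5 | triisopropyl{[8-(furan-2-yl)octyl]oxy}silane | CC(C)[Si](OCCCCCCCCc1ccco1)(C(C)C)C(C)C | intermediate
6 | (Z)-hex-3-en-1-ol | CC/C=C\CCO | starting material
7 | (Z)-hex-3-enal | CC/C=C\CC=O | intermediate
8 | (5-{8-[(triisopropylsilyl)oxy]octyl}furan-2-yl)lithium | [Li]c1ccc(CCCCCCCCO[Si](C(C)C)(C(C)C)C(C)C)o1 | intermediate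
9 | dichloro(5-{8-[(triisopropylsilyl)oxy]octyl}furan-2-yl)cerium | Cl[Ce](Cl)c1ccc(CCCCCCCCO[Si](C(C)C)(C(C)C)C(C)C)o1 | intermediate
10 | (Z)-1-(5-{8-[(triisopropylsilyl)oxy]octyl}furan-2-yl)hex-3-en-1-ol, racemic at the carbinol carbon | CC/C=C\CC(O)c1ccc(CCCCCCCCO[Si](C(C)C)(C(C)C)C(C)C)o1 | intermediate
11 | (4S,5R)-4-hydroxy-5-[(Z)-pent-2-en-1-yl]-4-{8-[(triisopropylsilyl)oxy]octyl}cyclopent-2-en-1-one (hydroxyl trans to pentenyl) | CC/C=C\C[C@H]1C(=O)C=C[C@]1(CCCCCCCCO[Si](C(C)C)(C(C)C)C(C)C)O | intermediate
12 | (1S,5R)-4-oxo-5-[(Z)-pent-2-en-1-yl]-1-{8-[(triisopropylsilyl)oxy]octyl}cyclopent-2-en-1-yl acetate | CC/C=C\C[C@H]1C(=O)C=C[C@]1(CCCCCCCCO[Si](C(C)C)(C(C)C)C(C)C)OC(C)=O | intermediate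
13 | (1S,5R)-1-(8-hydroxyoctyl)-4-oxo-5-[(Z)-pent-2-en-1-yl]cyclopent-2-en-1-yl acetate | CC/C=C\C[C@H]1C(=O)C=C[C@]1(CCCCCCCCO)OC(C)=O | intermediate
14 | (1S,5R)-4-oxo-1-(8-oxooctyl)-5-[(Z)-pent-2-en-1-yl]cyclopent-2-en-1-yl acetate | CC/C=C\C[C@H]1C(=O)C=C[C@]1(CCCCCCCC=O)OC(C)=O | intermediate
15 | 8-{(1S,5R)-1-acetoxy-4-oxo-5-[(Z)-pent-2-en-1-yl]cyclopent-2-en-1-yl}octanoic acid | CC/C=C\C[C@H]1C(=O)C=C[C@]1(CCCCCCCC(=O)O)OC(C)=O | target

Total step count: 8. Longest linear sequence: 7 (steps 1, 2, 4, 5, 6, 7, 8 from 8-bromooctan-1-ol); step 3 is a one-step side branch.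

Steps most likely to fail

Step 5. The chiral counter-anion may transfer too little of its asymmetry to the conrotation, giving low enantioselectivity. The furfuryl cation may also lose the allylic proton next to the cationic carbon and drain into a conjugated dienylfuran before water adds. The fallback uses known chemistry and sets out from 10: the racemic rearrangement with Dy(OTf)3 in MeCN/H2O at 80 °C, or with ZnCl2 in dioxane/H2O at reflux, should give the racemic trans ketol rac-(4S*,5R*)-4-hydroxy-5-[(Z)-pent-2-en-1-yl]-4-{8-[(triisopropylsilyl)oxy]octyl}cyclopent-2-en-1-one F1. This is resolved by preparative chromatography on a chiral stationary phase (amylose tris(3,5-dimethylphenylcarbamate) on silica). The (4S,5R) enantiomer is 11, where the route is rejoined, and (4R,5S)-4-hydroxy-5-[(Z)-pent-2-en-1-yl]-4-{8-[(triisopropylsilyl)oxy]octyl}cyclopent-2-en-1-one F2 is set aside.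

Step 4. The organometal may deprotonate the β,γ-unsaturated aldehyde instead of adding to it, leading to enolisation, migration of the alkene into conjugation and self-condensation. The fallback avoids an enolisable aldehyde and makes the Z-alkene last; it sets out from 5.
- Compound 5 is lithiated as in step 4 and quenched with DMF to give 5-{8-[(triisopropylsilyl)oxy]octyl}furan-2-carbaldehyde F3.
- Barbier propargylation (propargyl bromide, Zn, THF/aq. NH4Cl) gives 1-(5-{8-[(triisopropylsilyl)oxy]octyl}furan-2-yl)but-3-yn-1-ol F4.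
- The alkoxide–acetylide dianion (n-BuLi, 2.2 equiv, THF/DMPU, −78 °C) is ethylated at carbon with iodoethane to 1-(5-{8-[(triisopropylsilyl)oxy]octyl}furan-2-yl)hex-3-yn-1-ol F5.
- cis-Semihydrogenation (H2, Pd/CaCO3 poisoned with Pb(OAc)2, quinoline, EtOAc) returns the route at 10.

Step 6. Acylation of the hindered tertiary alcohol may be slow enough for acetolysis of the silyl ether, elimination across C4–C5 or epimerisation at C5 to compete. The fallback removes the ketone while the ester is installed; it sets out from 11.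
- Luche reduction (NaBH4, CeCl3·7H2O, MeOH, −78 °C) gives (1S,5S)-5-[(Z)-pent-2-en-1-yl]-1-{8-[(triisopropylsilyl)oxy]octyl}cyclopent-2-ene-1,4-diol F6; the new carbinol configuration is irrelevant.
- With no enolisable ketone present, forcing nucleophilic catalysis (Ac2O, DMAP, Et3N, CH2Cl2, 40 °C) can be used to give (1S,5S)-5-[(Z)-pent-2-en-1-yl]-1-{8-[(triisopropylsilyl)oxy]octyl}cyclopent-2-ene-1,4-diyl diacetate F7.
- Selective methanolysis of the secondary allylic acetate (K2CO3, MeOH, 0 °C) leaves the tertiary ester and gives (1S,5S)-4-hydroxy-5-[(Z)-pent-2-en-1-yl]-1-{8-[(triisopropylsilyl)oxy]octyl}cyclopent-2-en-1-yl acetate F8.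
- Dess–Martin oxidation restores the enone and returns the route at 12.

Further compounds
F1 | step 5 | rac-(4S*,5R*)-4-hydroxy-5-[(Z)-pent-2-en-1-yl]-4-{8-[(triisopropylsilyl)oxy]octyl}cyclopent-2-en-1-one (1:1 mixture of enantiomers) | CC/C=C\C[C@H]1C(=O)C=C[C@]1(CCCCCCCCO[Si](C(C)C)(C(C)C)C(C)C)O.CC/C=C\C[C@@H]1C(=O)C=C[C@@]1(CCCCCCCCO[Si](C(C)C)(C(C)C)C(C)C)O
F2 | step 5 | (4R,5S)-4-hydroxy-5-[(Z)-pent-2-en-1-yl]-4-{8-[(triisopropylsilyl)oxy]octyl}cyclopent-2-en-1-one | CC/C=C\C[C@@H]1C(=O)C=C[C@@]1(CCCCCCCCO[Si](C(C)C)(C(C)C)C(C)C)O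
F3 | step 4 | 5-{8-[(triisopropylsilyl)oxy]octyl}furan-2-carbaldehyde | O=Cc1ccc(CCCCCCCCO[Si](C(C)C)(C(C)C)C(C)C)o1
F4 | step 4 | 1-(5-{8-[(triisopropylsilyl)oxy]octyl}furan-2-yl)but-3-yn-1-ol (racemic) | C#CCC(O)c1ccc(CCCCCCCCO[Si](C(C)C)(C(C)C)C(C)C)o1
F5 | step 4 | 1-(5-{8-[(triisopropylsilyl)oxy]octyl}furan-2-yl)hex-3-yn-1-ol (racemic) | CCC#CCC(O)c1ccc(CCCCCCCCO[Si](C(C)C)(C(C)C)C(C)C)o1
F6 | step 6 | (1S,5S)-5-[(Z)-pent-2-en-1-yl]-1-{8-[(triisopropylsilyl)oxy]octyl}cyclopent-2-ene-1,4-diol (C4 configuration not defined) | CC/C=C\C[C@H]1C(O)C=C[C@]1(CCCCCCCCO[Si](C(C)C)(C(C)C)C(C)C)O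
F7 | step 6 | (1S,5S)-5-[(Z)-pent-2-en-1-yl]-1-{8-[(triisopropylsilyl)oxy]octyl}cyclopent-2-ene-1,4-diyl diacetate (C4 configuration not defined) | CC/C=C\C[C@H]1C(OC(C)=O)C=C[C@]1(CCCCCCCCO[Si](C(C)C)(C(C)C)C(C)C)OC(C)=O
F8 | step 6 | (1S,5S)-4-hydroxy-5-[(Z)-pent-2-en-1-yl]-1-{8-[(triisopropylsilyl)oxy]octyl}cyclopent-2-en-1-yl acetate (C4 configuration not defined) | CC/C=C\C[C@H]1C(O)C=C[C@]1(CCCCCCCCO[Si](C(C)C)(C(C)C)C(C)C)OC(C)=O
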